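Every percent of solid substrate charged stays somewhere, so ring, solid and an unseen remainder add up to the whole. In this flask the remainder was already 55.2% at 1.00 h.

- winter: solid substrate 3 M; temperature 5 °C; the very flask that is asked about, followed so far
- flask: solid substrate 3.0 M; temperature 5 °C; time 10 h

winter run (percent of the solid substrate charged)

| time / h | ring / % | solid substrate / % |
|---|---|---|
| 1.00 | 22.5 | 22.3 |
| 2.50 | 36.5 | 0.1 |
| 3.00 | 37.2 | 0 |
| 5.00 | 37.1 | 0.6 |
| 6.00 | 36.8 | 0.5 |
| 8.00 | 38.1 | 0 |

(scatter of a reading: 0.5 percentage points)

- solid substrate is a solid; its amount is given per volume of the solution
- what is taken out of ring is counted as made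
- at the start none of the solid substrate is in solution
- the earlier runs do not show what temperature does; that part of a forecast is a guess

- south-east: change nothing and wait 5.0 h more
- south: at 10 h raise the temperature by 20 K, then wait 5.0 h
- south-west: at 10 h take out 90% of the ring then present, then wait 5.0 h

- ring, in percent of the solid substrate first charged, at 10 h
- what to do for the largest gain in ring; "none" if nothing gains more than 2 percentage points (south-east / south / south-west / none)
- ring present, with what was taken out counted in, in percent of the solid substrate first charged, after south-east
- ring present, with what was taken out counted in, in percent of the solid substrate first charged, after south-west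

Control changed hands between 1.00 h and 2.50 h, as solid in the flask fell from 22.3% to 0.1% and ring stopped climbing. Solid was the limiting reagent. I reckoned the further gain in two ways.

The first way used the feed. I called W the reserve, the percent of the charge still able to become ring, read as the mean solid reading from 3.00 h on: 0.27 percentage points. That is less than one reading's scatter of 0.5 points. W counts the unseen remainder as dead, so it needed a check from elsewhere.

The second way used ring itself. Its climb from 3.00 h to 8.00 h, carried over 5.0 h, gave 0.9 points.

The two parted, the drift being larger than W, and the drift was the one that cheated. Ring went 37.2%, 36.8%, 38.1%, so the climb hangs on the last reading. Both stood below the 2 points margin. I therefore took the mean plateau, 37.3%, for this flask at 10 h.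

The forecast gave 37.3% (36.7% to 37.9%), 37.3% (36.6% to 38%) after south-east, 37.3% (36.5% to 39%) after south-west, and best: none, holding that “the plateau means substrate is exhausted, not that equilibrium is reached”.

The flask gave 37.1%, 37.1% after south-east and 37.1% after south-west. The gains were 0 points, 0 points and 0 points, so best was none.

    solid substrate ⇌ starting material, rate k1*(cs1 - [starting material]) while solid is left; crystals form when [starting material] > cs1 (solubility = 1.30 M, k = 7.00 × 10⁻⁴ s⁻¹)
    starting material → ring (k = 4.70 × 10⁻⁴ s⁻¹, Ea = 87.0 kJ mol⁻¹)
    2 starting material → open dimer (k = 0.00110 M⁻¹ s⁻¹, Ea = 70.0 kJ mol⁻¹)
    (constants at 5 °C)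

At 10.0 h the flask held 0% of solid substrate and 0% of starting material, and south-east brought 0 points, which sits with W below the margin. A neighbour flask charged with 0.75 M had 0% of its solid substrate still there at 10.0 h, so its ring, 48.5% of its own charge, had no reserve behind it, though that is a larger share of its charge than this flask's 37.1% of its own. Left until 100 h, the flask changed nothing: ring stood at 37.1% and open dimer at 62.9%.

The runs are simulated from invented constants; the scatter is artificial.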